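**Plan**

- Numbering (germacrane): ring A is the butenolide (O, C6, C7, C11, C12; C13 on C11), ring B the tetrahydrofuran (C1–C4 and O), ring C the ten-membered carbocycle (C1–C10). Feature used: C1 (hemiketal) and C8 (acyloxy carbon) are 1,4-related through C10–C9, the pattern of a C1-ketone homoenolate adding to a C8 aldehyde, and the C4 oxygen is gamma to C1, so the freed ketone closes ring B.
- Cuts: ring A back to a furan (C5=C6 and C12=O removed), C8 ester and C13 acetate off; C8–C9 and C1–O(C4) cut in one operation to a furan aldehyde carrying a 2-methylcyclopropanol; cyclopropanol back to a C1 gamma-lactone; C2–C3 and C5–C6 cut at the two CH2 groups of (R)-2-methylglycidol.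
- Forward: 3,4-disubstituted furan, then C6–C5 (furyllithium and glycidyl tosylate), then C3–C2 and the lactone (malonate), then the cyclopropanol (Kulinkovich), then rings C and B together, then side chain and acetate, then ring A by furan oxidation and dehydration.
- Stereochemistry: C4 from (R)-2-methylglycidol; C10 from the cis-selective Kulinkovich step after separation of its two cis diastereomers; C8 from the chiral amino-alcohol ligand on zinc; C1 dictated by C4 through the oxygen bridge; C2′ from methyl (S)-2-methylglycidate; C5=C6 geometry by the ring.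

Key step: step 11

Remark: hydroxy aldehyde 17 is expected to rest partly as its six-membered lactol (C4–O on C8); the two are ring–chain tautomers, treated as one compound and written in the open form.

**Route**

Step 1
Reactants: 1 dimethyl furan-3,4-dicarboxylate
Product: 2 furan-3,4-diyldimethanol
Conditions: LiAlH4, THF, 0 °C → rt
Reagents that add atoms: none
Why: Hydride reduction of both ester groups should give the symmetric diol; no stereocentre is involved.

Step 2
Reactants: 2 furan-3,4-diyldimethanol
Product: 3 mono-TBS ether of 2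
Conditions: NaH (1 equiv), THF, 0 °C; TBSCl (1 equiv), rt
Reagents that add atoms: tert-butyldimethylsilyl chloride, CC(C)(C)[Si](C)(C)Cl
Why: Silylation of a symmetric diol through its monosodium alkoxide should favour the mono-ether, which differentiates the future C13 arm (silylated) from the future C8 arm (free).

Step 3
Reactants: 3 mono-TBS ether
Product: 4 4-(TBSO-methyl)furan-3-carbaldehyde
Conditions: MnO2 (activated), CH2Cl2, rt
Reagents that add atoms: none
Why: MnO2 oxidises the furylic primary alcohol to the aldehyde (oxidation of a benzylic-type alcohol) and leaves the silyl ether alone.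

Step 4
Reactants: 4 furan-3-carbaldehyde
Product: 5 dioxolane acetal of 4
Conditions: Me3SiOCH2CH2OSiMe3, Me3SiOTf (cat.), CH2Cl2, −78 °C
Reagents that add atoms: 1,2-bis(trimethylsilyloxy)ethane, C[Si](C)(C)OCCO[Si](C)(C)C
Why: Aprotic silyl-transfer acetalisation masks C8 at the aldehyde oxidation level for the organometallic steps and provides the directing group for the lithiation, while the primary silyl ether tolerates the catalytic silyl triflate at low temperature.

Step 5
Reactants: 6 (R)-2-methylglycidol
Product: 7 (S)-2-methylglycidyl tosylate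
Conditions: TsCl, Et3N, 4-dimethylaminopyridine (cat.), CH2Cl2, 0 °C
Reagents that add atoms: 4-methylbenzenesulfonyl chloride, Cc1ccc(cc1)S(Cl)(=O)=O
Why: O-Sulfonylation of the primary alcohol makes a bis-electrophile whose epoxide CH2 becomes C5 and whose CH2OTs becomes C3; the quaternary centre is untouched and only its descriptor changes.

Step 6
Reactants: 5 dioxolane acetal, 7 (S)-2-methylglycidyl tosylate
Product: 10 furylmethyl methyl oxirane (C3–C4 epoxide), via furyllithium 8 (not isolated), via hydroxy tosylate 9 (not isolated)
Conditions: n-BuLi, THF, −78 → 0 °C; BF3·OEt2 then 7, −78 °C; crude 9, K2CO3, MeOH, rt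
Reagents that add atoms: none
Why: Directed ortho-lithiation places lithium on the furan alpha-carbon between the ring oxygen and the dioxolane-bearing carbon (C6), BF3-promoted SN2 opening of the epoxide at its CH2 terminus forms C5–C6, and the tertiary alkoxide then displaces the neighbouring tosylate (3-exo-tet) to transpose the epoxide; no bond to C4 is broken, so its configuration comes unchanged from 6.

Step 7
Reactants: 10 C3–C4 epoxide, 11 diethyl malonate
Product: 13 alpha-ethoxycarbonyl gamma-lactone, via hydroxy malonate 12 (not isolated)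
Conditions: NaOEt, EtOH, 70 °C; AcOH
Reagents that add atoms: none
Why: Sodiomalonate opens the 2,2-disubstituted epoxide at its CH2 (C3) by SN2 and the released tertiary alkoxide lactonises onto one ester (malonate–epoxide gamma-lactone synthesis); C4 is untouched and the extra centre at C2 disappears in step 8.

Step 8
Reactants: 13 alpha-ethoxycarbonyl gamma-lactone
Product: 14 C1 gamma-lactone
Conditions: NaCl, H2O, DMSO, 150 °C
Reagents that add atoms: none
Why: Krapcho dealkoxycarbonylation (chloride attack on the ethyl group, loss of CO2, protonation) removes the extra ester under neutral conditions that acetal, silyl ether and lactone should survive.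

Step 9
Reactants: 14 C1 gamma-lactone, 15 propylmagnesium bromide
Product: 16 cis-2-methylcyclopropanol diol (1R,10R)
Conditions: Ti(OiPr)4 (1.2 equiv), THF, 0 °C → rt, 15 (4 equiv) added slowly; aq. NH4Cl; preparative HPLC (chiral stationary phase)
Reagents that add atoms: none
Why: In this Kulinkovich cyclopropanation of a lactone the titanacyclopropane from the Grignard reagent delivers C9 and C10 to the carbonyl carbon, and the ring-closing step places the C1 side chain and the C10 methyl cis; the remote C4 centre is not expected to bias the face, so both cis diastereomers should form in comparable amounts, and the (1R,10R) isomer is separated from the (1S,10S) one, which fixes C10 of the target.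

Step 10
Reactants: 16 cyclopropanol diol
Product: 17 cyclopropanol furan aldehyde (key-step precursor)
Conditions: pyridinium p-toluenesulfonate (cat.), acetone/H2O 10:1, 40 °C
Reagents that add atoms: water, O
Why: Mild acid-catalysed hydrolysis of the electron-rich furyl dioxolane frees the C8 aldehyde under conditions that a tertiary cyclopropanol and a primary silyl ether are expected to tolerate, which avoids any oxidation in the presence of the cyclopropanol.

Step 11
Reactants: 17 cyclopropanol furan aldehyde
Product: 19 furan-bridged C1 hemiketal, via zinc homoenolate 18 (not isolated)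
Conditions: Zn(CH2SiMe3)2 (3.3 equiv), (2S)-3-exo-morpholinoisoborneol [(−)-MIB] (1.1 equiv), toluene, 0 → 40 °C, 17 added by syringe pump to 2 mM; aq. NH4Cl
Reagents that add atoms: none
Why: Proposed new method: the dialkylzinc turns both hydroxyls into zinc alkoxides, the cyclopropoxide opens by beta-carbon elimination at the less substituted C1–C9 bond to the primary alkylzinc 18 (a zinc homoenolate of the C1 ketone), and the amino-alkoxide ligand activates the C8 aldehyde and the C9–Zn bond for addition, while the Me3SiCH2 group on zinc does not transfer to aldehydes as an ethyl group would. The closest known reaction types are the dialkylzinc-mediated opening of cyclopropanols to zinc homoenolates with intermolecular capture by carbon electrophiles, the addition of zinc ester homoenolates to aldehydes, and amino-alcohol-accelerated alkylzinc additions to aryl aldehydes; their use for a ring closure is new. Ring C closes by C9 attacking the C8 carbonyl in a 10-exo-trig mode and ring B closes by the C4 zinc alkoxide adding to the C1 ketone in a 5-exo-trig mode, which also removes the ketone so that C10 cannot enolise. C8 is set by (−)-MIB, the ligand enantiomer that delivers alkyl groups to the Si face of aryl aldehydes (8S here); C1 follows C4 because the oxygen bridge can span C1 and C4 only with C5 and C10 cis on ring B; C10 is carried unchanged from 17 because no bond to it is made or broken. The step needs cleavage of C1–C9 and not C1–C10, which the preference for a primary over a secondary carbon–zinc bond secures, and ring closure in preference to oligomers, which high dilution and the resting lactol form of the aldehyde favour.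

Step 12
Reactants: 20 methyl (S)-2-methylglycidate
Product: 21 potassium (S)-2-methylglycidate
Conditions: KOH (1.0 equiv), MeOH, 0 °C → rt; evaporation
Reagents that add atoms: potassium hydroxide, [K+].[OH-]
Why: Saponification with one equivalent of hydroxide at low temperature should give the stable carboxylate salt without opening the epoxide; C2′ is untouched.

Step 13
Reactants: 19 furan-bridged C1 hemiketal, 21 potassium (S)-2-methylglycidate
Product: 23 C8 (S)-2-methylglycidate ester, via mixed anhydride 22 (not isolated)
Conditions: 21, 2,4,6-trichlorobenzoyl chloride, THF, rt; then 19, Et3N, 4-dimethylaminopyridine, toluene, rt → 40 °C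
Reagents that add atoms: none
Why: Yamaguchi esterification through the mixed anhydride acylates the secondary C8 alcohol with retention, while the tertiary hemiketal hydroxyl at C1 should stay free for steric reasons.

Step 14
Reactants: 23 C8 glycidate ester
Product: 24 C13 alcohol
Conditions: Bu4NF, AcOH (1:1), THF, 0 °C → rt
Reagents that add atoms: none
Why: Acetic acid-buffered fluoride cleaves the primary silyl ether through Si–F bond formation without epoxide opening, ester cleavage or base-induced epimerisation at C10.

Step 15
Reactants: 24 C13 alcohol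
Product: 25 C13 acetate
Conditions: Ac2O, pyridine, CH2Cl2, 0 °C
Reagents that add atoms: acetic anhydride, CC(=O)OC(C)=O
Why: Acetylation of the primary alcohol should be selective over the tertiary C1 hydroxyl when no acyl-transfer catalyst is present.

Step 16
Reactants: 25 C13 acetate
Product: 26 C8 chlorohydrin ester
Conditions: LiCl, AcOH, THF, rt
Reagents that add atoms: lithium chloride, [Li+].[Cl-]
Why: Chloride opens the glycidic ester at its unsubstituted CH2 under mild Brønsted acid activation (halohydrin formation from an epoxide); the quaternary C2′ is untouched, so the (2R) chlorohydrin arises from the (2S) epoxide by a change of priorities only.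

Step 17
Reactants: 26 C8 chlorohydrin ester
Product: 28 gamma-hydroxybutenolide (C6 epimers), via furan endoperoxide 27 (not isolated)
Conditions: O2, visible light, 5,10,15,20-tetraphenylporphyrin (cat.), iPr2NEt, CH2Cl2, −78 °C → rt
Reagents that add atoms: dioxygen, O=O
Why: Singlet oxygen adds to the furan in a [4+2] cycloaddition and the hindered amine removes the only bridgehead hydrogen (on C12) in a Kornblum–DeLaMare fragmentation, which puts the carbonyl at C12 and the hydroxyl at C6; the C6 epimers converge in step 18.

Step 18
Reactants: 28 gamma-hydroxybutenolide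
Product: 30 target CNP0414417.3, via pseudo-acid acetate 29 (not isolated)
Conditions: Ac2O, iPr2NEt, CH2Cl2, 0 °C → rt
Reagents that add atoms: none
Why: Acylation of the pseudo-acid hydroxyl (through its ring-opened carboxylate) and amine-assisted loss of acetic acid toward C5, the only hydrogen-bearing neighbour of C6, gives the enol lactone (enol lactonisation of a 4-oxo-2-enoic acid) without touching the two other tertiary hydroxyls; the ten-membered ring allows only the C5=C6 geometry with C4 cis to C7.

**Compound list**

1 | dimethyl furan-3,4-dicarboxylate | COC(=O)c1cocc1C(=O)OC | starting material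
2 | furan-3,4-diyldimethanol | OCc1cocc1CO | intermediate
3 | [4-({[tert-butyl(dimethyl)silyl]oxy}methyl)furan-3-yl]methanol | CC(C)(C)[Si](C)(C)OCc1cocc1CO | intermediate
4 | 4-({[tert-butyl(dimethyl)silyl]oxy}methyl)furan-3-carbaldehyde | CC(C)(C)[Si](C)(C)OCc1cocc1C=O | intermediate
5 | tert-butyl{[4-(1,3-dioxolan-2-yl)furan-3-yl]methoxy}dimethylsilane | CC(C)(C)[Si](C)(C)OCc1cocc1C2OCCO2 | intermediate
6 | (R)-2-methylglycidol, [(2R)-2-methyloxiran-2-yl]methanol | OC[C@]1(C)CO1 | starting material
7 | [(2S)-2-methyloxiran-2-yl]methyl 4-methylbenzenesulfonate | Cc1ccc(cc1)S(=O)(=O)OC[C@]1(C)CO1 | intermediate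
8 | [4-({[tert-butyl(dimethyl)silyl]oxy}methyl)-3-(1,3-dioxolan-2-yl)furan-2-yl]lithium (formed in the flask) | CC(C)(C)[Si](C)(C)OCc1coc([Li])c1C2OCCO2 | intermediate
9 | (2S)-3-[4-({[tert-butyl(dimethyl)silyl]oxy}methyl)-3-(1,3-dioxolan-2-yl)furan-2-yl]-2-hydroxy-2-methylpropyl 4-methylbenzenesulfonate (formed in the flask) | CC(C)(C)[Si](C)(C)OCc1coc(C[C@](C)(O)COS(=O)(=O)c3ccc(C)cc3)c1C2OCCO2 | intermediate
10 | tert-butyl{[4-(1,3-dioxolan-2-yl)-5-{[(2S)-2-methyloxiran-2-yl]methyl}furan-3-yl]methoxy}dimethylsilane | CC(C)(C)[Si](C)(C)OCc1coc(C[C@@]3(C)CO3)c1C2OCCO2 | intermediate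
11 | diethyl malonate | CCOC(=O)CC(=O)OCC | starting material
12 | diethyl 2-{(2R)-3-[4-({[tert-butyl(dimethyl)silyl]oxy}methyl)-3-(1,3-dioxolan-2-yl)furan-2-yl]-2-hydroxy-2-methylpropyl}propanedioate (formed in the flask) | CC(C)(C)[Si](C)(C)OCc1coc(C[C@](C)(O)CC(C(=O)OCC)C(=O)OCC)c1C2OCCO2 | intermediate
13 | ethyl (5R)-5-{[4-({[tert-butyl(dimethyl)silyl]oxy}methyl)-3-(1,3-dioxolan-2-yl)furan-2-yl]methyl}-5-methyl-2-oxooxolane-3-carboxylate (both C3 epimers) | CC(C)(C)[Si](C)(C)OCc1coc(C[C@@]3(C)CC(C(=O)OCC)C(=O)O3)c1C2OCCO2 | intermediate
14 | (5R)-5-{[4-({[tert-butyl(dimethyl)silyl]oxy}methyl)-3-(1,3-dioxolan-2-yl)furan-2-yl]methyl}-5-methyloxolan-2-one | CC(C)(C)[Si](C)(C)OCc1coc(C[C@@]3(C)CCC(=O)O3)c1C2OCCO2 | intermediate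
15 | propylmagnesium bromide | CCC[Mg]Br | starting material
16 | (1R,2R)-1-{(3R)-4-[4-({[tert-butyl(dimethyl)silyl]oxy}methyl)-3-(1,3-dioxolan-2-yl)furan-2-yl]-3-hydroxy-3-methylbutyl}-2-methylcyclopropan-1-ol | CC(C)(C)[Si](C)(C)OCc1coc(C[C@](C)(O)CC[C@@]3(O)C[C@H]3C)c1C2OCCO2 | intermediate
17 | 4-({[tert-butyl(dimethyl)silyl]oxy}methyl)-2-{(2R)-2-hydroxy-4-[(1R,2R)-1-hydroxy-2-methylcyclopropyl]-2-methylbutyl}furan-3-carbaldehyde | O=Cc1c(CO[Si](C)(C)C(C)(C)C)coc1C[C@](C)(O)CC[C@@]2(O)C[C@H]2C | intermediate
18 | zinc homoenolate (formed in the flask): (4R,10S) open-chain C1 ketone of 17 with C9–Zn–CH2SiMe3, C4–O–Zn–CH2SiMe3 and the C8 aldehyde intact | O=Cc1c(CO[Si](C)(C)C(C)(C)C)coc1C[C@](C)(O[Zn]C[Si](C)(C)C)CCC(=O)[C@H](C)C[Zn]C[Si](C)(C)C | intermediate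
19 | (1S,4R,8S,10R)-13-[(tert-butyldimethylsilyl)oxy]-1,4:6,12-diepoxygermacra-6,11-diene-1,8-diol (furan-bridged hemiketal) | CC(C)(C)[Si](C)(C)OCc1coc2C[C@@]3(C)CC[C@](O)(O3)[C@H](C)C[C@H](O)c12 | intermediate
20 | methyl (S)-2-methylglycidate, methyl (2S)-2-methyloxirane-2-carboxylate | COC(=O)[C@@]1(C)OC1 | starting material
21 | potassium (2S)-2-methyloxirane-2-carboxylate | [K+].[O-]C(=O)[C@@]1(C)OC1 | intermediate
22 | (2S)-2-methyloxirane-2-carboxylic 2,4,6-trichlorobenzoic anhydride (formed in the flask) | O=C(OC(=O)[C@@]1(C)OC1)c1c(Cl)cc(Cl)cc1Cl | intermediate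
23 | 19 esterified at O8 with the (2S)-2-methyloxirane-2-carbonyl group (1S,4R,8S,10R) | CC(C)(C)[Si](C)(C)OCc1coc2C[C@@]3(C)CC[C@](O)(O3)[C@H](C)C[C@H](OC(=O)[C@@]4(C)OC4)c12 | intermediate
24 | 23 with free C13 hydroxyl | OCc1coc2C[C@@]3(C)CC[C@](O)(O3)[C@H](C)C[C@H](OC(=O)[C@@]4(C)OC4)c12 | intermediate
25 | 13-O-acetate of 24 | CC(=O)OCc1coc2C[C@@]3(C)CC[C@](O)(O3)[C@H](C)C[C@H](OC(=O)[C@@]4(C)OC4)c12 | intermediate
26 | (1S,4R,8S,10R)-13-acetoxy-8-[(2R)-3-chloro-2-hydroxy-2-methylpropanoyloxy]-1,4:6,12-diepoxygermacra-6,11-dien-1-ol | CC(=O)OCc1coc2C[C@@]3(C)CC[C@](O)(O3)[C@H](C)C[C@H](OC(=O)[C@@](C)(O)CCl)c12 | intermediate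
27 | 6,12-endoperoxide of 26 (formed in the flask; O–O bridge across C6 and C12) | CC(=O)OCC1=C2C3(OOC1O3)C[C@@]4(C)CC[C@](O)(O4)[C@H](C)C[C@@H]2OC(=O)[C@@](C)(O)CCl | intermediate
28 | 6-hydroxy-5,6-dihydro derivative of the target (gamma-hydroxybutenolide, C6 epimers) | CC(=O)OCC1=C2C(O)(C[C@@]3(C)CC[C@](O)(O3)[C@H](C)C[C@@H]2OC(=O)[C@@](C)(O)CCl)OC1=O | intermediate
29 | 6-O-acetyl derivative of 28 (formed in the flask) | CC(=O)OCC1=C2C(OC(C)=O)(C[C@@]3(C)CC[C@](O)(O3)[C@H](C)C[C@@H]2OC(=O)[C@@](C)(O)CCl)OC1=O | intermediate
30 | CNP0414417.3, (1S,4R,8S,10R)-13-acetoxy-8-[(2R)-3-chloro-2-hydroxy-2-methylpropanoyloxy]-1,4-epoxy-1-hydroxygermacra-5E,7(11)-dien-6,12-olide | CC(=O)OCC1=C2/C(=C\[C@@]3(C)CC[C@](O)(O3)[C@H](C)C[C@@H]2OC(=O)[C@@](C)(O)CCl)OC1=O | target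

**Step count and risks**

Total step count: 18. Longest linear sequence: 16 steps (1 → 2 → 3 → 4 → 5 → 10 → 13 → 14 → 16 → 17 → 19 → 23 → 24 → 25 → 26 → 28 → 30; steps 5 and 12 lie on side branches).

Steps most likely to fail:

1. Step 11 (bears the new-method label).
   - What may go wrong: the aldehyde may stay locked as its zinc lactolate; the homoenolate may be protonated or enolised before the C–C bond forms; oligomers may form in place of the ten-membered ring; the ligand and the tether may disagree on the face of C8.
   - Fallback with known chemistry, setting out from 16 and coming back at 19: electrophilic ring opening of the cyclopropanol with N-iodosuccinimide (halogen delivered to the less substituted ring carbon C9) would give the C9 iodide as its five-membered C1 hemiketal, iodo hemiketal F1, in which ring B is already in place. Acetal hydrolysis as in step 10 would give iodo aldehyde F2. SmI2/HMPA in THF at high dilution would then close ring C by an intramolecular Barbier addition of C9 to the C8 aldehyde, giving 19; C8 would then rest on substrate control.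

2. Step 9.
   - What may go wrong: the remote C4 centre gives no facial discrimination, and the two cis diastereomers may not be resolved chromatographically.
   - Fallback, setting out from 14 and coming back at 19: the separation is moved behind the ring closure. The Kulinkovich product is taken on as the mixture of 16 and its diastereomer, (1S,10S)-cyclopropanol diol F3. Steps 10 and 11 turn F3 into the diastereomeric aldehyde F4 and then the C10-epimeric hemiketal F5. 19 and F5 are rigid bicyclic diastereomers that should separate on silica. F5 would be returned to 19 by base-mediated epimerisation alpha to the latent C1 ketone (DBU, toluene). In 19 the C10 methyl can sit between the two oxygen substituents of C1 and not next to the C2 methylene, which should favour the natural configuration.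

3. Step 18.
   - What may go wrong: acylation or ionisation may occur at the free C1 hemiketal hydroxyl (with loss of C10 integrity through an enol ether) in competition with elimination at C6, and the base may trigger loss of the C13 acetate from the dienolide.
   - Fallback, setting out from 26 and coming back at 30: the hemiketal is masked before ring A is oxidised. Pyridinium p-toluenesulfonate in methanol would convert 26 into C1 methyl ketal F6. Photooxygenation as in step 17 would give hydroxybutenolide methyl ketal F7. Dehydration, now possible under more forcing conditions (methanesulfonyl chloride, Et3N), would give 1-O-methyl dienolide F8. Brief treatment with pyridinium p-toluenesulfonate in wet acetone would exchange the ketal for the hemiketal and give 30.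

Further compounds
F1 | step 11 | iodo hemiketal: (5R)-2-[(2S)-1-iodopropan-2-yl]-5-methyl-5-{[4-(TBSO-methyl)-3-(1,3-dioxolan-2-yl)furan-2-yl]methyl}oxolan-2-ol (C1 anomers) | CC(C)(C)[Si](C)(C)OCc1coc(C[C@@]3(C)CCC(O)(O3)[C@H](C)CI)c1C2OCCO2
F2 | step 11 | iodo aldehyde: F1 with the dioxolane replaced by the free C8 aldehyde | O=Cc1c(CO[Si](C)(C)C(C)(C)C)coc1C[C@@]2(C)CCC(O)(O2)[C@H](C)CI
F3 | step 9 | (1S,2S)-cyclopropanol diastereomer of 16 | CC(C)(C)[Si](C)(C)OCc1coc(C[C@](C)(O)CC[C@]3(O)C[C@@H]3C)c1C2OCCO2
F4 | step 9 | (1S,2S)-cyclopropanol diastereomer of 17 | O=Cc1c(CO[Si](C)(C)C(C)(C)C)coc1C[C@](C)(O)CC[C@]2(O)C[C@@H]2C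
F5 | step 9 | C10 epimer of 19, (1S,4R,8S,10S) | CC(C)(C)[Si](C)(C)OCc1coc2C[C@@]3(C)CC[C@](O)(O3)[C@@H](C)C[C@H](O)c12
F6 | step 18 | C1 methyl ketal of 26 | CC(=O)OCc1coc2C[C@@]3(C)CC[C@](OC)(O3)[C@H](C)C[C@H](OC(=O)[C@@](C)(O)CCl)c12
F7 | step 18 | C1 methyl ketal of 28 (C6 epimers) | CC(=O)OCC1=C2C(O)(C[C@@]3(C)CC[C@](OC)(O3)[C@H](C)C[C@@H]2OC(=O)[C@@](C)(O)CCl)OC1=O
F8 | step 18 | 1-O-methyl ether of 30 | CC(=O)OCC1=C2/C(=C\[C@@]3(C)CC[C@](OC)(O3)[C@H](C)C[C@@H]2OC(=O)[C@@](C)(O)CCl)OC1=O
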